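C12–C13, C11=C12, C8=C17 and C4–C18 are cut first, then the ring-fusion bond C5–C10, then C4–C5, C1–C2 and C9–C10 (labdane numbering).
Enabling feature: C5–C10 is the only bond shared by rings A and B. It ties the fully substituted C10 (bearing the C20 methyl) to the C5 methine, so deleting it merges both rings into one carbocycle made of C1–C10. In that ring an exocyclic C10=C20 alkene lies opposite C5 of a C4=C5 alkylidene β-keto ester.
Forward order: the C5–C9/C11 chain is made, the C10/C1/C20 allyl unit is added at C9, and the C2–C4 acetoacetate unit is added at C1. The ten-membered ring is closed at C4–C5 and C4=C5 is introduced. One transannular bond then forms rings A and B together, and C17, C18, C19 and the C11–C16 dienyl butenolide follow.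
Stereochemistry: Sharpless epoxidation fixes C8 and C9, with C9 inverted on epoxide opening. A trans-fused 8,11-acetonide relays C9 to C10 and C5 in the key step. C4 comes from methylation anti to C20 and C3 from axial hydride delivery. C8 is later erased, and the E C11=C12 bond comes from the Takai olefination.
Key step: step 11

Remark: C8 is carried as a carbinol tied to O11 in an acetonide. A carbonyl derivative at C8 next to the doubly allylic C9–H would endanger the only source of chirality, and the dioxane also serves as turn element (step 9) and conformational lock (step 11).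
Remark: β-keto esters are drawn as keto tautomers, and C4 is a labile centre until step 16.

Step 1
Reactants: 1 5-chloropent-1-yne
Product: 3 6-chlorohex-2-yn-1-ol, via lithium acetylide 2 (not isolated)
Conditions: n-BuLi, THF, −78 °C; (CH2O)n, −78 °C to rt; H2O
Reagents that add atoms: n-butyllithium, [Li]CCCC (lithium, carried by 2 only); formaldehyde from paraformaldehyde, C=O
Why: Hydroxymethylation of a lithium acetylide with formaldehyde is routine, and the primary chloride is inert to the acetylide in THF without a dipolar cosolvent.

Step 2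
Reactants: 3 6-chlorohex-2-yn-1-ol
Product: 4 (E)-6-chlorohex-2-en-1-ol
Conditions: NaAlH2(OCH2CH2OMe)2, THF, 0 °C to rt; aq. work-up
Reagents that add atoms: none
Why: Alkoxide-directed trans-hydroalumination of a propargylic alcohol followed by protonolysis gives the (E)-allylic alcohol, and the primary chloride is not reduced at this temperature.

Step 3
Reactants: 4 (E)-6-chlorohex-2-en-1-ol
Product: 5 [(2S,3S)-3-(3-chloropropyl)oxiran-2-yl]methanol
Conditions: Ti(Oi-Pr)4 (10 mol %), L-(+)-diisopropyl tartrate (12 mol %), t-BuOOH, 4 Å MS, CH2Cl2, −20 °C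
Reagents that add atoms: tert-butyl hydroperoxide, CC(C)(C)OO
Why: Sharpless asymmetric epoxidation with L-(+)-tartrate delivers oxygen to the face of the (E)-allylic alcohol that gives the (2S,3S)-epoxide, which fixes C8 and, in still uninverted form, C9.

Step 4
Reactants: 5 [(2S,3S)-3-(3-chloropropyl)oxiran-2-yl]methanol; 6 (2-bromoallyl)trimethylsilane
Product: 8 (2R,3S)-6-chloro-2-[3-(trimethylsilyl)prop-1-en-2-yl]hexane-1,3-diol, via alkenyl Grignard reagent 7 (not isolated)
Conditions: 6, Mg, THF, rt; CuI (15 mol %), then 5, −40 to −15 °C; H2O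
Reagents that add atoms: magnesium, [Mg] (carried by 7 only)
Why: Copper-catalysed SN2 opening of a trans-2,3-epoxy alcohol by an alkenyl Grignard reagent occurs preferentially at C2 (here C9) with inversion, so the 1,3-diol should form with C9 R and the C8 carbinol untouched, the primary chloride being inert to the cuprate at this temperature.

Step 5
Reactants: 8 (2R,3S)-6-chloro-2-[3-(trimethylsilyl)prop-1-en-2-yl]hexane-1,3-diol
Product: 9 (4S,5R)-4-(3-chloropropyl)-2,2-dimethyl-5-[3-(trimethylsilyl)prop-1-en-2-yl]-1,3-dioxane
Conditions: 2,2-dimethoxypropane, PPTS (5 mol %), CH2Cl2, rt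
Reagents that add atoms: 2,2-dimethoxypropane, COC(C)(C)OC
Why: Acid-catalysed transketalisation closes the six-membered acetonide of the 1,3-diol with an acid too weak to protodesilylate the allylsilane, and in the chair both carbon arms (C7 and C10) are equatorial and gauche.

Step 6
Reactants: 9 (4S,5R)-4-(3-chloropropyl)-2,2-dimethyl-5-[3-(trimethylsilyl)prop-1-en-2-yl]-1,3-dioxane
Product: 10 (4S,5R)-5-(3-bromoprop-1-en-2-yl)-4-(3-chloropropyl)-2,2-dimethyl-1,3-dioxane
Conditions: NBS, CH2Cl2, −78 to −40 °C
Reagents that add atoms: N-bromosuccinimide, O=C1CCC(=O)N1Br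
Why: Bromodesilylation of an allylsilane (SE2' substitution) adds bromine to the methylene terminus and expels silicon, and because the allyl unit is symmetric about C10 the transposition only exchanges the roles of C1 and C20.

Step 7
Reactants: 10 (4S,5R)-5-(3-bromoprop-1-en-2-yl)-4-(3-chloropropyl)-2,2-dimethyl-1,3-dioxane; 11 methyl acetoacetate
Product: 13 methyl 6-[(4S,5R)-4-(3-chloropropyl)-2,2-dimethyl-1,3-dioxan-5-yl]-3-oxohept-6-enoate, via acetoacetate dianion 12 (not isolated)
Conditions: 11, NaH, THF, 0 °C; n-BuLi, 0 °C; 10, −78 to 0 °C; AcOH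
Reagents that add atoms: sodium hydride, [Na+].[H-], and n-butyllithium, [Li]CCCC (metals, carried by 12 only)
Why: γ-Alkylation of the acetoacetate dianion takes place at the more basic terminal carbon (C2) and selects the allylic bromide over the primary chloride, forming C1–C2.

Step 8
Reactants: 13 methyl 6-[(4S,5R)-4-(3-chloropropyl)-2,2-dimethyl-1,3-dioxan-5-yl]-3-oxohept-6-enoate
Product: 14 methyl 6-[(4S,5R)-4-(3-iodopropyl)-2,2-dimethyl-1,3-dioxan-5-yl]-3-oxohept-6-enoate
Conditions: NaI, acetone, reflux
Reagents that add atoms: sodium iodide, [Na+].[I-]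
Why: Finkelstein exchange, driven by precipitation of NaCl, turns the so far dormant chloride into the leaving group needed for ring closure.

Step 9
Reactants: 14 methyl 6-[(4S,5R)-4-(3-iodopropyl)-2,2-dimethyl-1,3-dioxan-5-yl]-3-oxohept-6-enoate
Product: 15 ten-membered β-keto ester (8S,9R; C4 epimers): ring C1–C10 with C3 ketone, C4 CO2Me, exocyclic C10=C20 and trans-fused 8,11-O-isopropylidene dioxane
Conditions: Cs2CO3, MeCN, 70 °C, syringe-pump addition of 14 (final about 1 mM)
Reagents that add atoms: none
Why: Intramolecular C-alkylation of a β-keto ester enolate by a primary iodide under pseudo-high dilution is the established carbanion route to medium and large carbocycles; here the trans-4,5-disubstituted dioxane holds both arms gauche and two ring atoms (C3, C10) are trigonal, which lowers the entropic and transannular cost, while the C4 epimer mixture is of no consequence.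

Step 10
Reactants: 15 ten-membered β-keto ester
Product: 19 ring-E ten-membered alkylidene β-keto ester (8S,9R), via sodium enolate 16 (not isolated), via selenide 17 (not isolated), via selenoxide 18 (not isolated)
Conditions: NaH, THF, 0 °C; PhSeCl, −78 °C; then H2O2 (30 % aq.), pyridine, CH2Cl2, 0 °C; used at once
Reagents that add atoms: sodium hydride, [Na+].[H-] (sodium, carried by 16 only); benzeneselenenyl chloride, Cl[Se]c1ccccc1 (PhSe, carried by 17 and 18 only); hydrogen peroxide, OO (oxygen, carried by 18 only)
Why: Selenenylation of the preformed enolate (faster than addition of PhSeCl to the alkene) and selenoxide syn elimination is the standard dehydrogenation of macrocyclic β-keto esters; only C5 carries β-hydrogens, and syn eliminations in ten-membered rings run through the conformer with C3 and C6 far apart, which gives the E ring alkene (C3 trans to C6; CIP descriptor Z because CO2Me outranks C3).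

Step 11
Reactants: 19 ring-E ten-membered alkylidene β-keto ester
Product: 20 tricyclic β-keto ester (4R,5R,8S,9R,10R): trans-decalin with C3 ketone, equatorial C4 CO2Me, axial C20 methyl on C10, H5 anti to C20, dioxane trans-fused at C8–C9
Conditions: Fe(acac)3 (30 mol %), Ph(i-PrO)SiH2, degassed THF–i-PrOH (4:1), 0.005 M, rt
Reagents that add atoms: none
Why: Proposed new method: the iron hydride generated from Fe(acac)3 and the silane transfers a hydrogen atom to C20 of the electron-neutral 1,1-disubstituted alkene, which creates the C20 methyl group and a nucleophilic tertiary radical at C10; this radical bonds transannularly to the electrophilic C5, and the C4 radical left between ketone and ester is reduced by divalent iron and protonated by i-PrOH to the β-keto ester. The closest known reaction types are the iron-hydride reductive coupling of unactivated with electron-poor alkenes (also in ring-forming mode) and the transannular closure of (E)-cyclodecenes and cyclodecadienes to trans-decalins, but a hydrogen-atom-transfer Giese addition across a ten-membered ring is not documented. The single new bond closes ring B (C5–C10) in 6-exo-trig mode, C4 staying outside, and ring A (C1–C5, C10) in 6-endo-trig mode, both acceptor carbons ending inside. C10 is controlled by the trans-fused dioxane, which admits only the chair of the nascent ring B with O8 and C11 equatorial, so that C5 meets the radical face that leaves C20 axial and cis to C11; C5 is controlled by the ring-E alkene within the chair–chair array, where C4 and C6 are equatorial and H5 is axial and anti to C20 (trans fusion); C4 is protonated last and settles as the equatorial ester or its enol. The step needs hydrogen atom transfer to C10=C20 and not to C4=C5 (the unhindered methylene terminus gives a tertiary radical, the acceptor is trisubstituted and electron-poor), attack at C5 and not at C4 (C5 is the β-position of both carbonyl groups and C4 is fully substituted) and closure ahead of a second hydrogen atom transfer to C10 (C5 and C10 are in contact across the ring and the silane is kept dilute).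

Step 12
Reactants: 20 tricyclic β-keto ester
Product: 21 8,11-diol β-keto ester (4R,5R,8S,9R,10R): trans-decalin with equatorial C8 OH and equatorial C9 CH2OH
Conditions: AcOH–H2O (4:1), 40 °C
Reagents that add atoms: none
Why: Acetal hydrolysis in aqueous acetic acid removes the acetonide, whose steering role is over, and leaves the methyl β-keto ester untouched.

Step 13
Reactants: 21 8,11-diol β-keto ester
Product: 22 11-O-TBS ether of 21 (4R,5R,8S,9R,10R)
Conditions: TBSCl, imidazole, CH2Cl2, 0 °C
Reagents that add atoms: tert-butyldimethylsilyl chloride, CC(C)(C)[Si](C)(C)Cl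
Why: Silylation with TBSCl and imidazole at 0 °C discriminates sterically in favour of the primary C11 hydroxyl over the secondary C8 hydroxyl.

Step 14
Reactants: 22 11-O-TBS ether
Product: 23 3,8-diketo ester (4R,5R,9R,10R) with C9 CH2OTBS equatorial
Conditions: Dess–Martin periodinane, CH2Cl2, 0 °C to rt
Reagents that add atoms: none
Why: Dess–Martin oxidation converts the C8 carbinol into the ketone under near-neutral conditions that do not eliminate the β-silyloxy group; the auxiliary C8 centre is erased and C9 keeps its thermodynamically favoured equatorial arm.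

Step 15
Reactants: 23 3,8-diketo ester
Product: 26 8(17)-methylene β-keto ester (4R,5R,9R,10R), via diketo ester enolate 24 (not isolated), via methylene ester enolate 25 (not isolated)
Conditions: Ph3PCH3Br, KOt-Bu (excess), THF, 0 to 40 °C; AcOH
Reagents that add atoms: methyltriphenylphosphonium bromide, C[P+](c1ccccc1)(c1ccccc1)c1ccccc1.[Br-] (CH2 = C17); potassium tert-butoxide, CC(C)(C)[O-].[K+] (potassium, carried by 24 and 25 only)
Why: Wittig methylenation in which the first equivalent of base stores the C3 ketone and the ester as the unreactive β-keto ester enolate, so that the non-stabilised ylide attacks only the C8 ketone, as is usual for 8-oxo drimane and labdane intermediates.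

Step 16
Reactants: 26 8(17)-methylene β-keto ester
Product: 27 C4-methylated keto ester (4S,5S,9R,10R): C18 methyl equatorial, CO2Me axial and cis to C20
Conditions: MeI, K2CO3, acetone, rt to 40 °C
Reagents that add atoms: iodomethane, CI
Why: C-Alkylation of a cyclic β-keto ester in which MeI approaches C4 from the equatorial side, anti to the axial C20 methyl, so that the ester (future C19) ends axial, the known outcome for 10-methyl-3-oxodecalin-4-carboxylates.

Step 17
Reactants: 27 C4-methylated keto ester
Product: 28 3,19-diol (3R,4R,5S,9R,10R) with equatorial C3 OH, axial C4 CH2OH, C11 OTBS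
Conditions: LiAlH4, Et2O, −10 to 0 °C; H2O, aq. NaOH
Reagents that add atoms: none
Why: LiAlH4 reduces ester and ketone in one operation, hydride reaching C3 along the axial trajectory on the face opposite to the axial C4 and C10 substituents, which gives the equatorial alcohol as with other 4,4-disubstituted 3-oxo terpenoids.

Step 18
Reactants: 28 3,19-diol
Product: 29 19-acetate (3R,4R,5S,9R,10R) with free C3 OH and C11 OTBS
Conditions: AcCl, 2,4,6-collidine, CH2Cl2, −78 °C
Reagents that add atoms: acetyl chloride, CC(=O)Cl
Why: Kinetic acylation at low temperature selects the primary C19 hydroxyl over the secondary C3 hydroxyl, which is flanked by the quaternary C4.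

Step 19
Reactants: 29 19-acetate
Product: 30 19-acetoxy-3,11-diol (3R,4R,5S,9R,10R)
Conditions: HF·pyridine, pyridine, THF, 0 °C to rt
Reagents that add atoms: none
Why: Fluoride cleavage of the primary silyl ether in a buffered, non-basic medium avoids migration of the acetyl group from O19 to O3.

Step 20
Reactants: 30 19-acetoxy-3,11-diol
Product: 31 C11 aldehyde (3R,4R,5S,9R,10R)
Conditions: TEMPO (20 mol %), PhI(OAc)2, CH2Cl2, rt
Reagents that add atoms: none
Why: Oxoammonium oxidation is selective for primary over hindered secondary alcohols and is mild enough not to move C8=C17 into conjugation or to epimerise C9.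

Step 21
Reactants: 31 C11 aldehyde
Product: 32 (E)-C11=C12 iodoalkene (3R,4R,5S,9R,10R)
Conditions: CrCl2, CHI3, THF–dioxane, 0 °C to rt
Reagents that add atoms: iodoform, IC(I)I
Why: Takai olefination is non-basic, tolerates hydroxyl and acetate, and gives the (E)-iodoalkene, all the more with an α-branched aldehyde.

Step 22
Reactants: 33 furan-2(5H)-one
Product: 35 3-bromofuran-2(5H)-one, via dibromolactone 34 (not isolated)
Conditions: Br2, CH2Cl2, reflux; Et3N, 0 °C
Reagents that add atoms: bromine, BrBr
Why: Bromination–dehydrobromination: bromine adds to the butenolide and removal of the acidic α-hydrogen expels the β-bromide, which leaves the α-bromobutenolide.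

Step 23
Reactants: 35 3-bromofuran-2(5H)-one
Product: 36 3-(tributylstannyl)furan-2(5H)-one
Conditions: (Bu3Sn)2, Pd(PPh3)4 (5 mol %), toluene, 100 °C
Reagents that add atoms: hexabutyldistannane, CCCC[Sn](CCCC)(CCCC)[Sn](CCCC)(CCCC)CCCC
Why: Palladium-catalysed stannylation of an alkenyl bromide with a distannane (oxidative addition to zerovalent palladium, transmetalation, reductive elimination).

Step 24
Reactants: 32 (E)-C11=C12 iodoalkene; 36 3-(tributylstannyl)furan-2(5H)-one
Product: 37 target, 19-O-acetyl-14-deoxy-11,12-didehydroandrographolide (3R,4R,5S,9R,10R,11E)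
Conditions: Pd2(dba)3 (5 mol %), AsPh3 (20 mol %), CuI (10 mol %), DMF, rt to 40 °C
Reagents that add atoms: none
Why: Stille coupling of an (E)-iodoalkene with an α-stannyl butenolide retains the alkene geometry under neutral conditions, so that acetate, free C3 hydroxyl, exocyclic alkene and the doubly allylic C9–H survive.

Compound list
1 | 5-chloropent-1-yne | C#CCCCCl | starting material
2 | (5-chloropent-1-yn-1-yl)lithium | [Li]C#CCCCCl | intermediate
3 | 6-chlorohex-2-yn-1-ol | OCC#CCCCCl | intermediate
4 | (E)-6-chlorohex-2-en-1-ol | OC/C=C/CCCCl | intermediate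
5 | [(2S,3S)-3-(3-chloropropyl)oxiran-2-yl]methanol | ClCCC[C@@H]1O[C@H]1CO | intermediate
6 | (2-bromoallyl)trimethylsilane | C=C(Br)C[Si](C)(C)C | starting material
7 | [3-(trimethylsilyl)prop-1-en-2-yl]magnesium bromide | C=C([Mg]Br)C[Si](C)(C)C | intermediate
8 | (2R,3S)-6-chloro-2-[3-(trimethylsilyl)prop-1-en-2-yl]hexane-1,3-diol | ClCCC[C@H](O)[C@@H](CO)C(=C)C[Si](C)(C)C | intermediate
9 | (4S,5R)-4-(3-chloropropyl)-2,2-dimethyl-5-[3-(trimethylsilyl)prop-1-en-2-yl]-1,3-dioxane | ClCCC[C@@H]1OC(C)(C)OC[C@H]1C(=C)C[Si](C)(C)C | intermediate
10 | (4S,5R)-5-(3-bromoprop-1-en-2-yl)-4-(3-chloropropyl)-2,2-dimethyl-1,3-dioxane | ClCCC[C@@H]1OC(C)(C)OC[C@H]1C(=C)CBr | intermediate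
11 | methyl acetoacetate | COC(=O)CC(C)=O | starting material
12 | sodium lithium dianion of methyl acetoacetate | [Na+].[Li+].COC(=O)[CH-]C(=O)[CH2-] | intermediate
13 | methyl 6-[(4S,5R)-4-(3-chloropropyl)-2,2-dimethyl-1,3-dioxan-5-yl]-3-oxohept-6-enoate | ClCCC[C@@H]1OC(C)(C)OC[C@H]1C(=C)CCC(=O)CC(=O)OC | intermediate
14 | methyl 6-[(4S,5R)-4-(3-iodopropyl)-2,2-dimethyl-1,3-dioxan-5-yl]-3-oxohept-6-enoate | ICCC[C@@H]1OC(C)(C)OC[C@H]1C(=C)CCC(=O)CC(=O)OC | intermediate
15 | ten-membered β-keto ester (8S,9R; C4 epimers), C3 ketone, C4 CO2Me, C10=C20, trans-fused 8,11-acetonide | C=C1CCC(=O)C(C(=O)OC)CCC[C@@H]2OC(C)(C)OC[C@@H]12 | intermediate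
16 | sodium enolate of 15 | [Na+].C=C1CCC([O-])=C(C(=O)OC)CCC[C@@H]2OC(C)(C)OC[C@@H]12 | intermediate
17 | C4 phenylselenide of 15 | C=C1CCC(=O)C([Se]c3ccccc3)(C(=O)OC)CCC[C@@H]2OC(C)(C)OC[C@@H]12 | intermediate
18 | selenoxide of 17 | C=C1CCC(=O)C([Se](=O)c3ccccc3)(C(=O)OC)CCC[C@@H]2OC(C)(C)OC[C@@H]12 | intermediate
19 | ring-E ten-membered alkylidene β-keto ester (8S,9R; C3 trans to C6 across C4=C5) | C=C1CCC(=O)/C(C(=O)OC)=C/CC[C@@H]2OC(C)(C)OC[C@@H]12 | intermediate
20 | tricyclic trans-decalin β-keto ester (4R,5R,8S,9R,10R) with trans-fused 8,11-acetonide | COC(=O)[C@H]1C(=O)CC[C@]2(C)[C@@H]1CC[C@@H]3OC(C)(C)OC[C@@H]23 | intermediate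
21 | 8,11-diol β-keto ester (4R,5R,8S,9R,10R) | COC(=O)[C@H]1C(=O)CC[C@]2(C)[C@@H]1CC[C@H](O)[C@H]2CO | intermediate
22 | 11-O-TBS 8-hydroxy β-keto ester (4R,5R,8S,9R,10R) | COC(=O)[C@H]1C(=O)CC[C@]2(C)[C@@H]1CC[C@H](O)[C@H]2CO[Si](C)(C)C(C)(C)C | intermediate
23 | 11-O-TBS 3,8-diketo ester (4R,5R,9R,10R) | COC(=O)[C@H]1C(=O)CC[C@]2(C)[C@@H]1CCC(=O)[C@H]2CO[Si](C)(C)C(C)(C)C | intermediate
24 | potassium enolate of 23 | [K+].COC(=O)C1=C([O-])CC[C@]2(C)[C@@H]1CCC(=O)[C@H]2CO[Si](C)(C)C(C)(C)C | intermediate
25 | potassium enolate of 26 | [K+].COC(=O)C1=C([O-])CC[C@]2(C)[C@@H]1CCC(=C)[C@H]2CO[Si](C)(C)C(C)(C)C | intermediate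
26 | 11-O-TBS 8(17)-methylene β-keto ester (4R,5R,9R,10R) | COC(=O)[C@H]1C(=O)CC[C@]2(C)[C@@H]1CCC(=C)[C@H]2CO[Si](C)(C)C(C)(C)C | intermediate
27 | C4-methylated keto ester (4S,5S,9R,10R), axial CO2Me | COC(=O)[C@]1(C)C(=O)CC[C@]2(C)[C@@H]1CCC(=C)[C@H]2CO[Si](C)(C)C(C)(C)C | intermediate
28 | 11-O-TBS 3,19-diol (3R,4R,5S,9R,10R) | OC[C@]1(C)[C@H](O)CC[C@]2(C)[C@@H]1CCC(=C)[C@H]2CO[Si](C)(C)C(C)(C)C | intermediate
29 | 11-O-TBS 19-acetate (3R,4R,5S,9R,10R) | CC(=O)OC[C@]1(C)[C@H](O)CC[C@]2(C)[C@@H]1CCC(=C)[C@H]2CO[Si](C)(C)C(C)(C)C | intermediate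
30 | 19-acetoxy-3,11-diol (3R,4R,5S,9R,10R) | CC(=O)OC[C@]1(C)[C@H](O)CC[C@]2(C)[C@@H]1CCC(=C)[C@H]2CO | intermediate
31 | 19-acetoxy-3-hydroxy C11 aldehyde (3R,4R,5S,9R,10R) | CC(=O)OC[C@]1(C)[C@H](O)CC[C@]2(C)[C@@H]1CCC(=C)[C@H]2C=O | intermediate
32 | (E)-12-iodo C11=C12 alkene (3R,4R,5S,9R,10R) | CC(=O)OC[C@]1(C)[C@H](O)CC[C@]2(C)[C@@H]1CCC(=C)[C@H]2/C=C/I | intermediate
33 | furan-2(5H)-one | O=C1C=CCO1 | starting material
34 | 3,4-dibromodihydrofuran-2(3H)-one | O=C1OCC(Br)C1Br | intermediate
35 | 3-bromofuran-2(5H)-one | O=C1OCC=C1Br | intermediate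
36 | 3-(tributylstannyl)furan-2(5H)-one | CCCC[Sn](CCCC)(CCCC)C1=CCOC1=O | intermediate
37 | 19-O-acetyl-14-deoxy-11,12-didehydroandrographolide (CNP0346413.1) | C=C1CC[C@@H]2[C@](C)(COC(C)=O)[C@H](O)CC[C@@]2(C)[C@@H]1/C=C/C1=CCOC1=O | target

Total step count: 24. Longest linear sequence: 22 (steps 1–21 and 24, from 1).

Steps most likely to fail

1. Step 11. The C10 radical may be quenched by a second hydrogen atom transfer before it reaches C5. The hydride–silane system may reduce the acceptor in conjugate fashion. Closure may also run through a non-chair array and erode the trans fusion.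
Fallback, from 19 back to 20: the radical is made by halogen abstraction instead of hydrogen atom transfer. Ionic Markovnikov addition of one equivalent of anhydrous HBr (CH2Cl2, −78 °C) to the exocyclic alkene, to which the electron-poor C4=C5 bond is inert, would give the tertiary C10 bromide F1. Slow addition of Bu3SnH with AIBN in refluxing benzene would then run the classical stannane-mediated Giese cyclisation across the ring. The C4 radical takes its hydrogen from the stannane to give 20.

2. Step 9. Intermolecular alkylation (oligomerisation) and O-alkylation of the enolate may outrun the slow closure of a ten-membered ring.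

3. Step 10. The syn elimination may proceed through the conformer that leads to the Z ring alkene, or the strained E alkylidene may isomerise on handling. Either loss of geometry would carry over into cis ring fusion.

Further compounds
F1 | step 11 | tertiary C10 bromide of 19 (8S,9R; C10 epimers), ring-E alkylidene β-keto ester | CC1(Br)CCC(=O)/C(C(=O)OC)=C/CC[C@@H]2OC(C)(C)OC[C@@H]12
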